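**Plan**

- Cuts, in retrosynthetic order: the six benzyl ethers; the interflavan bond C4(upper)–C8(lower); then, in the lower flavan-3-ol, both bonds joining ring A to ring C (C4–C4a and O1–C8a) together; the upper unit is cut at C2–aryl back to a chromone.
- Enabling feature: in the lower unit O1 and C4 sit on adjacent ring A carbons (C8a, C4a) and the C5 oxygen flanks C4a. Ring A can therefore enter as the aryne C4a≡C8a of 3,5-bis(benzyloxy)benzene: the C5–O bond steers an alkoxide O1 to C8a, and the carbanion left at C4a closes ring C on a C4 chloride.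
- Forward order: ring A as an ortho-silylaryl triflate; the C2–C3–C4 chain with ring B by Evans glycolate aldol, reduction and chlorination; aryne annulation makes ring C; the upper flavanone comes from a chromone by asymmetric conjugate addition, then reduction; Friedel–Crafts union at C8; hydrogenolysis.
- Stereochemistry: lower C2 and C3 come from the auxiliary-controlled syn aldol and are carried through untouched; upper C2 comes from the Pd(OCOCF3)2/(R)-t-BuPyOx catalyst; upper C4 comes from axial attack on the flavan-4-yl cation, trans to the 2-aryl group.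

Key step: step 8

Assumption: the facial sense of the Pd(OCOCF3)2/t-BuPyOx conjugate addition established for cyclic enones is taken to hold for chromone 25, so the (R)-ligand is chosen to reach the (2S)-flavanone.

**Route**

Step 1
Reactants: 1 3,5-bis(benzyloxy)phenol
Product: 2 3,5-bis(benzyloxy)phenyl N-(propan-2-yl)carbamate
Conditions: i-PrNCO, Et3N (cat.), CH2Cl2, rt
Reagents that add atoms: isopropyl isocyanate, CC(C)N=C=O
Why: Base-catalysed addition of the phenol to the isocyanate (carbamoylation) installs the directing group for ortho-metalation, which can later be removed without acid.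

Step 2
Reactants: 2 3,5-bis(benzyloxy)phenyl N-(propan-2-yl)carbamate
Product: 6 3,5-bis(benzyloxy)-2-(trimethylsilyl)phenyl N-(propan-2-yl)carbamate, via N-silyl carbamate 3 (not isolated), via ortho-lithiated N-silyl carbamate 4 (not isolated), via N,C-bis(silyl) carbamate 5 (not isolated)
Conditions: TMSOTf, TMEDA, Et2O, 0 °C → rt; n-BuLi (2 equiv), TMEDA, −78 °C; TMSCl, −78 °C → rt; sat. aq. NH4Cl
Reagents that add atoms: chlorotrimethylsilane, C[Si](C)(C)Cl (trimethylsilyl triflate, C[Si](C)(C)OS(=O)(=O)C(F)(F)F, leaves its silyl group only in 3 to 5)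
Why: Directed ortho-metalation of the N-silylated carbamate should occur at one of the two equivalent positions flanked by the carbamate and a benzyloxy group, the aryllithium is trapped by TMSCl, and the mild aqueous work-up frees the N–H without protodesilylation.

Step 3
Reactants: 6 3,5-bis(benzyloxy)-2-(trimethylsilyl)phenyl N-(propan-2-yl)carbamate
Product: 8 3,5-bis(benzyloxy)-2-(trimethylsilyl)phenyl trifluoromethanesulfonate, via silylphenol 7 (not isolated)
Conditions: DBU, Et2NH, MeCN, 40 °C; then PhNTf2, rt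
Reagents that add atoms: N-phenylbis(trifluoromethanesulfonimide), O=S(=O)(N(c1ccccc1)S(=O)(=O)C(F)(F)F)C(F)(F)F
Why: E1cB cleavage of the N-monoalkyl carbamate (the isocyanate is trapped by Et2NH) frees the phenoxide, which is triflated in the same pot to give the ortho-silylaryl triflate aryne precursor under non-acidic conditions.

Step 4
Reactants: 9 (4S)-4-benzyl-1,3-oxazolidin-2-one; 10 (benzyloxy)acetyl chloride
Product: 12 (4S)-4-benzyl-3-[(benzyloxy)acetyl]-1,3-oxazolidin-2-one, via N-lithio oxazolidinone 11 (not isolated)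
Conditions: n-BuLi, THF, −78 °C; then 10, −78 → 0 °C
Reagents that add atoms: none
Why: N-acylation of the lithiated oxazolidinone by the acid chloride gives the glycolate imide needed for the auxiliary-controlled aldol.

Step 5
Reactants: 12 (4S)-4-benzyl-3-[(benzyloxy)acetyl]-1,3-oxazolidin-2-one; 13 4-(benzyloxy)benzaldehyde
Product: 16 (4S)-4-benzyl-3-[(2S,3R)-2-(benzyloxy)-3-[4-(benzyloxy)phenyl]-3-hydroxypropanoyl]-1,3-oxazolidin-2-one, via Z boron enolate 14 (not isolated), via boron aldolate 15 (not isolated)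
Conditions: Bu2BOTf, Et3N, CH2Cl2, −78 → 0 °C; 13, −78 → 0 °C; pH 7 buffer, MeOH, 30% H2O2, 0 °C
Reagents that add atoms: none
Why: Evans syn aldol: the Z boron enolate reacts through a chair (Zimmerman–Traxler) transition state on the face left open by the auxiliary benzyl group, setting the 2S,3R syn pair that becomes C3 and C2 of the lower flavan.

Step 6
Reactants: 16 (4S)-4-benzyl-3-[(2S,3R)-2-(benzyloxy)-3-[4-(benzyloxy)phenyl]-3-hydroxypropanoyl]-1,3-oxazolidin-2-one
Product: 17 (1R,2R)-2-(benzyloxy)-1-[4-(benzyloxy)phenyl]propane-1,3-diol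
Conditions: LiBH4, MeOH (1 equiv), THF, 0 °C
Reagents that add atoms: none
Why: Reductive cleavage of the N-acyl oxazolidinone by LiBH4 gives the 1,3-diol and releases the auxiliary without touching either stereocenter.

Step 7
Reactants: 17 (1R,2R)-2-(benzyloxy)-1-[4-(benzyloxy)phenyl]propane-1,3-diol
Product: 19 (1R,2S)-2-(benzyloxy)-1-[4-(benzyloxy)phenyl]-3-chloropropan-1-ol, via primary mesylate 18 (not isolated)
Conditions: MsCl (1.05 equiv), 2,4,6-collidine, CH2Cl2, −10 °C; then LiCl, DMF, 60 °C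
Reagents that add atoms: lithium chloride, [Li+].[Cl-] (methanesulfonyl chloride, CS(=O)(=O)Cl, leaves atoms only in 18)
Why: Hindered-base sulfonylation selects the primary hydroxyl, and SN2 displacement by chloride (Finkelstein-type) installs a leaving group at the future C4 while the benzylic alcohol stays free and both stereocenters are untouched (the descriptor at C2 changes only through the priority rules).

Step 8
Reactants: 19 (1R,2S)-2-(benzyloxy)-1-[4-(benzyloxy)phenyl]-3-chloropropan-1-ol; 8 3,5-bis(benzyloxy)-2-(trimethylsilyl)phenyl trifluoromethanesulfonate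
Product: 23 (2R,3R)-3,5,7-tris(benzyloxy)-2-[4-(benzyloxy)phenyl]-3,4-dihydro-2H-chromene, via potassium alkoxide 20 (not isolated), via 3,5-bis(benzyloxy)benzyne 21 (not isolated), via aryl anion 22 (not isolated)
Conditions: KH, THF, 0 °C; then 8 (1.5 equiv), KF, 18-crown-6, THF, 0 °C → rt
Reagents that add atoms: none
Why: Proposed new method: fluoride removes the silyl group of 8 and triflate leaves to give aryne 21; alkoxide 20 adds to the aryne carbon that becomes C8a (distal to the neighbouring benzyloxy group), and the aryl anion 22 formed at C4a, flanked by two oxygen substituents, displaces the primary chloride. The closest known reaction types are the aryne annulation of salicylate esters to xanthones (O-addition to the aryne, then capture of the aryl anion by a tethered electrophile) and the Parham cyclialkylation of ortho-lithiated aryl 3-halopropyl ethers to chromans. Ring C closes in the 6-exo-tet mode; the competing 4-exo-tet closure of 20 to an oxetane is slow for a chloride, and the 3-O-benzyl group excludes epoxide formation. No stereocenter is formed: C2 and C3 come unchanged from the aldol because neither of their C–O bonds is touched, so the syn aldol pattern becomes the 2,3-cis relation of the epi series. The step needs regioselective addition to the unsymmetrical aryne, which the inductively withdrawing benzyloxy group next to the triple bond secures by placing the negative charge on the adjacent carbon (aryne distortion model), and it needs the aryl anion to survive until it cyclises, which the proton-free medium (KH, no amine, no alcohol, no MeCN) secures.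

Step 9
Reactants: 24 7-hydroxy-4H-chromen-4-one
Product: 25 7-(benzyloxy)-4H-chromen-4-one
Conditions: BnBr, K2CO3, DMF, 60 °C
Reagents that add atoms: benzyl bromide, BrCc1ccccc1
Why: Williamson ether synthesis on the acidic vinylogous-ester phenol protects the 7-hydroxyl as the ether used throughout.

Step 10
Reactants: 25 7-(benzyloxy)-4H-chromen-4-one; 26 [4-(benzyloxy)phenyl]boronic acid
Product: 27 (2S)-7-(benzyloxy)-2-[4-(benzyloxy)phenyl]-2,3-dihydro-4H-chromen-4-one
Conditions: Pd(OCOCF3)2 (5 mol %), (R)-t-BuPyOx (6 mol %), NH4PF6, H2O, ClCH2CH2Cl, 60 °C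
Reagents that add atoms: none
Why: Catalytic asymmetric conjugate addition of the arylboronic acid to the chromone (transmetalation, insertion of C2=C3 into the aryl–Pd bond, protonolysis of the enolate) should set C2 as S under control of the tert-butyl group of the pyridine-oxazoline ligand.

Step 11
Reactants: 27 (2S)-7-(benzyloxy)-2-[4-(benzyloxy)phenyl]-2,3-dihydro-4H-chromen-4-one
Product: 28 (2S,4S)-7-(benzyloxy)-2-[4-(benzyloxy)phenyl]-3,4-dihydro-2H-chromen-4-ol
Conditions: NaBH4, THF/MeOH, 0 °C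
Reagents that add atoms: none
Why: Carbonyl reduction by axial hydride delivery should give the 2,4-cis alcohol; the C4 configuration is of no consequence because this centre is ionised in the next step, and the fast low-temperature reduction avoids ring opening at C2.

Step 12
Reactants: 28 (2S,4S)-7-(benzyloxy)-2-[4-(benzyloxy)phenyl]-3,4-dihydro-2H-chromen-4-ol; 23 (2R,3R)-3,5,7-tris(benzyloxy)-2-[4-(benzyloxy)phenyl]-3,4-dihydro-2H-chromene (3 equiv)
Product: 30 (2R,3R)-3,5,7-tris(benzyloxy)-2-[4-(benzyloxy)phenyl]-8-[(2S,4R)-7-(benzyloxy)-2-[4-(benzyloxy)phenyl]-3,4-dihydro-2H-chromen-4-yl]-3,4-dihydro-2H-chromene, via flavan-4-yl cation 29 (not isolated)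
Conditions: BF3·OEt2, 4 Å MS, CH2Cl2, −78 → −30 °C
Reagents that add atoms: none
Why: Friedel–Crafts alkylation of the proanthocyanidin type, a net dehydrative coupling in which the 4-hydroxyl of 28 and the C8 hydrogen of 23 leave as water: BF3 ionises the 4-hydroxyl to cation 29 (stabilised by the ring oxygen and the para 7-benzyloxy group), the phloroglucinol-type ring of 23 attacks through C8 (less hindered than C6, which lies between two benzyloxy groups) along the axial trajectory of the sofa cation, trans to the pseudo-equatorial 2-aryl group, which should set C4 as R (2,4-trans); the excess of 23 limits over-alkylation.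

Step 13
Reactants: 30 (2R,3R)-3,5,7-tris(benzyloxy)-2-[4-(benzyloxy)phenyl]-8-[(2S,4R)-7-(benzyloxy)-2-[4-(benzyloxy)phenyl]-3,4-dihydro-2H-chromen-4-yl]-3,4-dihydro-2H-chromene
Product: 31 (2R,3R)-8-[(2S,4R)-7-hydroxy-2-(4-hydroxyphenyl)-3,4-dihydro-2H-chromen-4-yl]-2-(4-hydroxyphenyl)-3,4-dihydro-2H-chromene-3,5,7-triol
Conditions: H2 (1 atm), Pd(OH)2/C, THF/MeOH, rt
Reagents that add atoms: none
Why: Catalytic hydrogenolysis cleaves the five aryl benzyl ethers and the 3-O-benzyl ether, while the ring C–O bonds and the interflavan C–C bond should persist under these mild conditions, as in proanthocyanidin syntheses.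

**Compound list**

1 | 3,5-bis(benzyloxy)phenol | Oc1cc(OCc2ccccc2)cc(OCc2ccccc2)c1 | starting material
2 | 3,5-bis(benzyloxy)phenyl N-(propan-2-yl)carbamate | CC(C)NC(=O)Oc1cc(OCc2ccccc2)cc(OCc2ccccc2)c1 | intermediate
3 | 3,5-bis(benzyloxy)phenyl N-(propan-2-yl)-N-(trimethylsilyl)carbamate | CC(C)N([Si](C)(C)C)C(=O)Oc1cc(OCc2ccccc2)cc(OCc2ccccc2)c1 | intermediate
4 | [2,4-bis(benzyloxy)-6-{[(propan-2-yl)(trimethylsilyl)carbamoyl]oxy}phenyl]lithium | CC(C)N([Si](C)(C)C)C(=O)Oc1cc(OCc2ccccc2)cc(OCc2ccccc2)c1[Li] | intermediate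
5 | 3,5-bis(benzyloxy)-2-(trimethylsilyl)phenyl N-(propan-2-yl)-N-(trimethylsilyl)carbamate | CC(C)N([Si](C)(C)C)C(=O)Oc1cc(OCc2ccccc2)cc(OCc2ccccc2)c1[Si](C)(C)C | intermediate
6 | 3,5-bis(benzyloxy)-2-(trimethylsilyl)phenyl N-(propan-2-yl)carbamate | CC(C)NC(=O)Oc1cc(OCc2ccccc2)cc(OCc2ccccc2)c1[Si](C)(C)C | intermediate
7 | 3,5-bis(benzyloxy)-2-(trimethylsilyl)phenol (present as its DBU salt) | Oc1cc(OCc2ccccc2)cc(OCc2ccccc2)c1[Si](C)(C)C | intermediate
8 | 3,5-bis(benzyloxy)-2-(trimethylsilyl)phenyl trifluoromethanesulfonate | C[Si](C)(C)c1c(OCc2ccccc2)cc(OCc2ccccc2)cc1OS(=O)(=O)C(F)(F)F | intermediate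
9 | (4S)-4-benzyl-1,3-oxazolidin-2-one | O=C1N[C@@H](Cc2ccccc2)CO1 | starting material
10 | (benzyloxy)acetyl chloride | ClC(=O)COCc1ccccc1 | starting material
11 | lithium salt of (4S)-4-benzyl-1,3-oxazolidin-2-one | [Li]N1[C@@H](Cc2ccccc2)COC1=O | intermediate
12 | (4S)-4-benzyl-3-[(benzyloxy)acetyl]-1,3-oxazolidin-2-one | O=C(COCc1ccccc1)N1[C@@H](Cc2ccccc2)COC1=O | intermediate
13 | 4-(benzyloxy)benzaldehyde | O=Cc1ccc(OCc2ccccc2)cc1 | starting material
14 | dibutylboron (Z)-enolate of 12 | CCCCB(CCCC)O/C(=C\OCc1ccccc1)N1[C@@H](Cc2ccccc2)COC1=O | intermediate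
15 | dibutylboron aldolate of 16 | O=C(N1[C@@H](Cc2ccccc2)COC1=O)[C@@H](OCc1ccccc1)[C@H](OB(CCCC)CCCC)c1ccc(OCc2ccccc2)cc1 | intermediate
16 | (4S)-4-benzyl-3-[(2S,3R)-2-(benzyloxy)-3-[4-(benzyloxy)phenyl]-3-hydroxypropanoyl]-1,3-oxazolidin-2-one | O=C(N1[C@@H](Cc2ccccc2)COC1=O)[C@@H](OCc1ccccc1)[C@H](O)c1ccc(OCc2ccccc2)cc1 | intermediate
17 | (1R,2R)-2-(benzyloxy)-1-[4-(benzyloxy)phenyl]propane-1,3-diol | OC[C@@H](OCc1ccccc1)[C@H](O)c1ccc(OCc2ccccc2)cc1 | intermediate
18 | (2R,3R)-2-(benzyloxy)-3-[4-(benzyloxy)phenyl]-3-hydroxypropyl methanesulfonate | CS(=O)(=O)OC[C@@H](OCc1ccccc1)[C@H](O)c1ccc(OCc2ccccc2)cc1 | intermediate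
19 | (1R,2S)-2-(benzyloxy)-1-[4-(benzyloxy)phenyl]-3-chloropropan-1-ol | ClC[C@@H](OCc1ccccc1)[C@H](O)c1ccc(OCc2ccccc2)cc1 | intermediate
20 | potassium (1R,2S)-2-(benzyloxy)-1-[4-(benzyloxy)phenyl]-3-chloropropan-1-olate | [K+].ClC[C@@H](OCc1ccccc1)[C@H]([O-])c1ccc(OCc2ccccc2)cc1 | intermediate
21 | 3,5-bis(benzyloxy)benzyne (1,2-didehydro-3,5-bis(benzyloxy)benzene) | C1#CC(OCc2ccccc2)=CC(OCc2ccccc2)=C1 | intermediate
22 | [2-{(1R,2S)-2-(benzyloxy)-1-[4-(benzyloxy)phenyl]-3-chloropropoxy}-4,6-bis(benzyloxy)phenyl]potassium | ClC[C@@H](OCc1ccccc1)[C@H](Oc1cc(OCc2ccccc2)cc(OCc2ccccc2)c1[K])c1ccc(OCc2ccccc2)cc1 | intermediate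
23 | (2R,3R)-3,5,7-tris(benzyloxy)-2-[4-(benzyloxy)phenyl]-3,4-dihydro-2H-chromene (tetra-O-benzyl-epiafzelechin) | C(c1ccccc1)Oc1cc(OCc2ccccc2)c2c(c1)O[C@H](c1ccc(OCc3ccccc3)cc1)[C@H](OCc1ccccc1)C2 | intermediate
24 | 7-hydroxy-4H-chromen-4-one | O=c1ccoc2cc(O)ccc12 | starting material
25 | 7-(benzyloxy)-4H-chromen-4-one | O=c1ccoc2cc(OCc3ccccc3)ccc12 | intermediate
26 | [4-(benzyloxy)phenyl]boronic acid | OB(O)c1ccc(OCc2ccccc2)cc1 | starting material
27 | (2S)-7-(benzyloxy)-2-[4-(benzyloxy)phenyl]-2,3-dihydro-4H-chromen-4-one | O=C1C[C@@H](c2ccc(OCc3ccccc3)cc2)Oc2cc(OCc3ccccc3)ccc12 | intermediate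
28 | (2S,4S)-7-(benzyloxy)-2-[4-(benzyloxy)phenyl]-3,4-dihydro-2H-chromen-4-ol | O[C@H]1C[C@@H](c2ccc(OCc3ccccc3)cc2)Oc2cc(OCc3ccccc3)ccc12 | intermediate
29 | (2S)-7-(benzyloxy)-2-[4-(benzyloxy)phenyl]-3,4-dihydro-2H-chromen-4-ylium hydroxytrifluoroborate | [CH+]1C[C@@H](c2ccc(OCc3ccccc3)cc2)Oc2cc(OCc3ccccc3)ccc12.O[B-](F)(F)F | intermediate
30 | (2R,3R)-3,5,7-tris(benzyloxy)-2-[4-(benzyloxy)phenyl]-8-[(2S,4R)-7-(benzyloxy)-2-[4-(benzyloxy)phenyl]-3,4-dihydro-2H-chromen-4-yl]-3,4-dihydro-2H-chromene | C(c1ccccc1)Oc1ccc([C@@H]2C[C@@H](c3c(OCc4ccccc4)cc(OCc4ccccc4)c4c3O[C@H](c3ccc(OCc5ccccc5)cc3)[C@H](OCc3ccccc3)C4)c3ccc(OCc4ccccc4)cc3O2)cc1 | intermediate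
31 | (2R,3R)-8-[(2S,4R)-7-hydroxy-2-(4-hydroxyphenyl)-3,4-dihydro-2H-chromen-4-yl]-2-(4-hydroxyphenyl)-3,4-dihydro-2H-chromene-3,5,7-triol | Oc1ccc([C@@H]2C[C@@H](c3c(O)cc(O)c4c3O[C@H](c3ccc(O)cc3)[C@H](O)C4)c3ccc(O)cc3O2)cc1 | target

**Step count**

Total steps: 13. Longest linear sequence: 7 steps (steps 4, 5, 6, 7, 8, 12, 13).

**Steps most likely to fail**

1. Step 8 (aryne annulation). The aryl anion may be protonated before it closes the ring, leaving only the O-aryl ether; the alkoxide may close on its own chloride; or the alkoxide may add at the other aryne carbon.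
   Fallback, known chemistry, setting out from 13 and 1 and returning at 23: vinylmagnesium bromide (THF, 0 °C) would add to 13 to give racemic 1-[4-(benzyloxy)phenyl]prop-2-en-1-ol F1. Sharpless kinetic resolution (Ti(OiPr)4, L-(+)-diisopropyl tartrate, t-BuOOH in deficit, 4 Å sieves, CH2Cl2, −20 °C) should then epoxidise the fast-reacting (R)-enantiomer to the erythro epoxy alcohol (S)-[4-(benzyloxy)phenyl][(2R)-oxiran-2-yl]methanol F2. Mitsunobu etherification with phenol 1 (PPh3, DIAD, toluene, 0 °C) inverts the carbinol centre and gives (2R)-2-[(R)-[3,5-bis(benzyloxy)phenoxy][4-(benzyloxy)phenyl]methyl]oxirane F3. A 6-endo epoxide–arene cyclisation (AuCl3/AgOTf cat., ClCH2CH2Cl, or hexafluoroisopropanol) forms the C4–C4a bond and gives (2R,3R)-5,7-bis(benzyloxy)-2-[4-(benzyloxy)phenyl]-3,4-dihydro-2H-chromen-3-ol F4, and NaH with BnBr (DMF, 0 °C) benzylates the 3-hydroxyl to reach 23.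

2. Step 12 (interflavan coupling). Facial selectivity at the cationic C4 may be poor, attack may occur through C6 instead of C8, the product may be alkylated again, or the cation may lose a proton to the flav-3-ene.
   Fallback, setting out from 23 and 28 and returning at 31: the protecting groups of the nucleophile are removed before the union so that the coupling runs as the classical reversible condensation of a free phloroglucinol ring. Hydrogenolysis of 23 (H2, Pd(OH)2/C, THF/MeOH) gives (2R,3R)-2-(4-hydroxyphenyl)-3,4-dihydro-2H-chromene-3,5,7-triol (epiafzelechin) F5. F5 in excess is condensed with 28 under protic acid (0.1 M HCl in dioxane/EtOH, rt), where the far more nucleophilic free ring A should capture the cation, and the C8-linked 2,4-trans dimer (2R,3R)-8-[(2S,4R)-7-(benzyloxy)-2-[4-(benzyloxy)phenyl]-3,4-dihydro-2H-chromen-4-yl]-2-(4-hydroxyphenyl)-3,4-dihydro-2H-chromene-3,5,7-triol F6 is separated. Hydrogenolysis of the two remaining benzyl ethers of F6 gives 31.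

3. Step 10 (asymmetric conjugate addition). The electron-rich boronic acid may undergo protodeboronation, the catalyst may turn over poorly, or the face selectivity may be low or opposite to the assumed sense.
   Fallback, setting out from 13 and returning at 28: Claisen–Schmidt condensation of 13 with commercial 1-[4-(benzyloxy)-2-hydroxyphenyl]ethan-1-one (KOH, EtOH, rt) gives (E)-1-[4-(benzyloxy)-2-hydroxyphenyl]-3-[4-(benzyloxy)phenyl]prop-2-en-1-one F7. Oxa-Michael ring closure (NaOAc, EtOH, reflux) gives racemic 7-(benzyloxy)-2-[4-(benzyloxy)phenyl]-2,3-dihydro-4H-chromen-4-one F8. Asymmetric transfer hydrogenation with kinetic resolution (RuCl(p-cymene)[(S,S)-TsDPEN], HCO2H/Et3N, rt, stopped near half conversion) should reduce the (2S)-enantiomer preferentially to the cis alcohol 28, which is separated from the unreacted (2R)-ketone.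

Further compounds
F1 | step 8 | 1-[4-(benzyloxy)phenyl]prop-2-en-1-ol (racemic) | C=CC(O)c1ccc(OCc2ccccc2)cc1
F2 | step 8 | (S)-[4-(benzyloxy)phenyl][(2R)-oxiran-2-yl]methanol | O[C@@H](c1ccc(OCc2ccccc2)cc1)[C@H]1CO1
F3 | step 8 | (2R)-2-[(R)-[3,5-bis(benzyloxy)phenoxy][4-(benzyloxy)phenyl]methyl]oxirane | C(c1ccccc1)Oc1cc(OCc2ccccc2)cc(O[C@H](c2ccc(OCc3ccccc3)cc2)[C@H]2CO2)c1
F4 | step 8 | (2R,3R)-5,7-bis(benzyloxy)-2-[4-(benzyloxy)phenyl]-3,4-dihydro-2H-chromen-3-ol | C(c1ccccc1)Oc1cc(OCc2ccccc2)c2c(c1)O[C@H](c1ccc(OCc3ccccc3)cc1)[C@H](O)C2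
F5 | step 12 | (2R,3R)-2-(4-hydroxyphenyl)-3,4-dihydro-2H-chromene-3,5,7-triol (epiafzelechin) | Oc1cc(O)c2c(c1)O[C@H](c1ccc(O)cc1)[C@H](O)C2
F6 | step 12 | (2R,3R)-8-[(2S,4R)-7-(benzyloxy)-2-[4-(benzyloxy)phenyl]-3,4-dihydro-2H-chromen-4-yl]-2-(4-hydroxyphenyl)-3,4-dihydro-2H-chromene-3,5,7-triol | C(c1ccccc1)Oc1ccc([C@@H]2C[C@@H](c3c(O)cc(O)c4c3O[C@H](c3ccc(O)cc3)[C@H](O)C4)c3ccc(OCc4ccccc4)cc3O2)cc1
F7 | step 10 | (E)-1-[4-(benzyloxy)-2-hydroxyphenyl]-3-[4-(benzyloxy)phenyl]prop-2-en-1-one | O=C(/C=C/c1ccc(OCc2ccccc2)cc1)c1ccc(OCc2ccccc2)cc1O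
F8 | step 10 | 7-(benzyloxy)-2-[4-(benzyloxy)phenyl]-2,3-dihydro-4H-chromen-4-one (racemic) | O=C1CC(c2ccc(OCc3ccccc3)cc2)Oc2cc(OCc3ccccc3)ccc12
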